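**Plan**

- **Cuts, in retrosynthetic order:** the allyl ester at C15, then C13=C14, the acyl–O bonds at C6 and C7, C6–H and C7–O of an 8-en-6-one, C9–C11, C5–H/C6–O and C8–CH3. The last cut is C4–C5, which opens ring A back to a cyclohexane-1,3-dione.
- **Enabling feature:** in ring A (C1–C5, C10) the gem-dimethyl carbon C4 is bonded directly to C5, the fusion carbon shared with ring B (C5–C10). A C5 alkenylpalladium can therefore add to a 2-methylallyl terminus hung from C10 through C1–C3. This makes C4–C5 and leaves Pd–CH2 on a carbon with no beta-hydrogen, which is reduced to the second C4 methyl.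
- **Forward order:** ring B is bought as the dione, the C1–C4 chain and the C10 methyl are attached, and ring A closes in step 7. Next come the C8 methyl, the C9 enol triflate and the C6 oxygen, installed while the only other C=C is the inert triflate alkene. C11–C13 and C16 follow by Negishi coupling, then C7/C6 oxygenation and acylation, and C14–C15 by olefination.
- **Stereochemistry:** C10 comes from catalytic asymmetric monoreduction of the prochiral dione (temporary C9 carbinol). C5 comes from alpha-face hydroboration opposite the C10 methyl, C7 from alpha-face enolate hydroxylation, C6 from alpha-face hydride delivery, and 13E from the olefination.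

Key step: step 7

Remark on the chemistry: labdane numbering is used for the bicycles and for their monocyclic precursors, and alpha means the face opposite the C10 methyl. The target is read as 5α-H, 6β-OAc, 7α-isovalerate, 10β-CH3 (5S,6S,7S,10S), 13E. The C8-methylated ketone is carried as a mixture of C8 epimers because C8 becomes trigonal one step later.

**Route**

Step 1
Reactants: 1 ethyl 4-methylpent-4-enoate
Product: 2 4-methylpent-4-enal
Conditions: i-Bu2AlH (DIBAL-H, 1.05 equiv), CH2Cl2, −78 °C; aq. potassium sodium tartrate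
Reagents that add atoms: none
Why: Partial ester reduction with one equivalent of i-Bu2AlH at −78 °C is the standard ester-to-aldehyde conversion, and the unactivated 1,1-disubstituted alkene does not react at this temperature.

Step 2
Reactants: 2 4-methylpent-4-enal; 3 cyclohexane-1,3-dione
Product: 5 2-(4-methylpent-4-en-1-yl)cyclohexane-1,3-dione, via alkylidene dione 4 (not isolated)
Conditions: L-proline (20 mol %), diethyl 2,6-dimethyl-1,4-dihydropyridine-3,5-dicarboxylate (Hantzsch ester, 1.0 equiv), CH2Cl2, rt
Reagents that add atoms: none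
Why: Organocatalytic three-component reductive alkylation (Knoevenagel condensation, then Hantzsch ester transfer hydrogenation): the electron-poor C=C of 4 takes up hydride faster than a second dione can add, so C-monoalkylation should result where an unactivated alkyl halide would mainly O-alkylate.

Step 3
Reactants: 5 2-(4-methylpent-4-en-1-yl)cyclohexane-1,3-dione; 6 iodomethane
Product: 7 2-methyl-2-(4-methylpent-4-en-1-yl)cyclohexane-1,3-dione
Conditions: MeI (3 equiv), K2CO3, acetone, reflux
Reagents that add atoms: iodomethane 6, CI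
Why: C-alkylation of the stabilised 2-alkyl-1,3-dione enolate with the small, soft electrophile MeI creates the quaternary carbon that becomes C10 (still prochiral, the two carbonyls being enantiotopic), and carbonate in acetone avoids retro-Claisen opening of the non-enolisable product.

Step 4
Reactants: 7 2-methyl-2-(4-methylpent-4-en-1-yl)cyclohexane-1,3-dione
Product: 8 (2R,3R)-3-hydroxy-2-methyl-2-(4-methylpent-4-en-1-yl)cyclohexan-1-one (C9 OH trans to the C10 methyl)
Conditions: (S)-1-methyl-3,3-diphenyltetrahydro-1H,3H-pyrrolo[1,2-c][1,3,2]oxazaborole ((S)-Me-CBS, 15 mol %), catecholborane (1.1 equiv), toluene, −78 → −40 °C; aqueous work-up; chromatographic removal of the OH/CH3-cis diastereomer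
Reagents that add atoms: none
Why: Corey–Bakshi–Shibata reduction used as a desymmetrisation: the (S)-catalyst, reading the quaternary carbon as the large group, makes the carbinol R, and the substrate accepts hydride on the face carrying the smaller methyl group, so only one enantiotopic carbonyl satisfies both demands and C10 is fixed in the sense that maps onto 10S of the target, while catecholborane leaves the tethered alkene alone at this temperature.

Step 5
Reactants: 8 (2R,3R)-hydroxy ketone
Product: 9 (2R,3R)-3-(tert-butyldimethylsilyloxy)-2-methyl-2-(4-methylpent-4-en-1-yl)cyclohexan-1-one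
Conditions: TBSCl, imidazole, DMF, rt → 40 °C
Reagents that add atoms: tert-butyldimethylsilyl chloride, CC(C)(C)[Si](C)(C)Cl
Why: Standard silyl ether formation masks the C9 hydroxyl so that the strong base of the next step cannot trigger retro-aldol cleavage of the beta-hydroxy ketone, and no stereocentre is touched.

Step 6
Reactants: 9 silyloxy ketone
Product: 11 (5R,6R)-5-(tert-butyldimethylsilyloxy)-6-methyl-6-(4-methylpent-4-en-1-yl)cyclohex-1-en-1-yl trifluoromethanesulfonate (C5 enol triflate), via potassium enolate 10 (not isolated)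
Conditions: KN(SiMe3)2 (KHMDS, 1.1 equiv), THF, −78 °C; PhNTf2, −78 → 0 °C
Reagents that add atoms: N-phenylbis(trifluoromethanesulfonimide), O=S(=O)(N(c1ccccc1)S(=O)(=O)C(F)(F)F)C(F)(F)F
Why: Kinetic enolate O-triflation: C10 is quaternary, so the C5 ketone can enolise only toward C6 and a single enol triflate regioisomer can form.

Step 7
Reactants: 11 C5 enol triflate
Product: 12 tert-butyldimethyl{[(1R,8aS)-5,5,8a-trimethyl-1,2,3,5,6,7,8,8a-octahydronaphthalen-1-yl]oxy}silane (4,4,10-trimethyl octalin with the C5–C6 double bond and 9α-OTBS)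
Conditions: Pd(OAc)2 (10 mol %), PPh3 (25 mol %), HCO2Na (1.5 equiv, added in portions), Et4NCl (1 equiv), DMF, 80 °C
Reagents that add atoms: none
Why: Zerovalent palladium, formed in situ from Pd(OAc)2 and PPh3, inserts into the C5–O bond of the triflate, and the C5 alkenylpalladium adds syn across the tethered alkene so that C5 bonds to the internal carbon C4 and palladium ends on the terminal CH2; this neopentyl palladium, lacking any beta-hydrogen, takes up formate, loses CO2 and reductively eliminates C–H, turning the CH2 into the second C4 methyl. The closest known reaction type is the reductive Heck cyclisation, that is, intramolecular carbopalladation with formate hydride capture, as used to build quaternary carbons through neopentyl palladium intermediates. Ring A closes in the 6-exo-trig mode, because the three-atom link C1–C3 brings the substituted alkene carbon within reach of C5 while the 7-endo alternative would need a strained, twisted insertion geometry. No stereocentre is created, since C4 ends with two identical methyl groups and C5 stays trigonal, and C9 and C10 are spectators. Two selectivities are needed: insertion must outrun hydride transfer to the alkenylpalladium, and hydride capture must outrun 3-exo insertion of the neopentyl palladium into the new C5–C6 alkene. The first is secured by a low concentration of dissolved formate (sparingly soluble HCO2Na in portions, with chloride occupying palladium), and the second by the strain and reversibility of the 3-exo closure onto a trisubstituted alkene, which leaves formate capture as the only irreversible exit.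

Step 8
Reactants: 12 octalin silyl ether
Product: 13 (1R,8aS)-5,5,8a-trimethyl-1,2,3,5,6,7,8,8a-octahydronaphthalen-1-ol (9α-OH)
Conditions: 48 % aq. HF, MeCN, rt
Reagents that add atoms: none
Why: Fluoride-driven desilylation (strong Si–F bond) frees the hindered C9 alcohol, and the weakly acidic medium cannot move the C5–C6 alkene because both flanking carbons C4 and C10 are quaternary.

Step 9
Reactants: 13 octalinol
Product: 14 (8aS)-5,5,8a-trimethyl-3,5,6,7,8,8a-hexahydronaphthalen-1(2H)-one (C9 ketone)
Conditions: Dess–Martin periodinane, CH2Cl2, rt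
Reagents that add atoms: none
Why: Dess–Martin oxidation converts the hindered secondary alcohol into the C9 ketone under neutral conditions that spare the alkene, and the auxiliary C9 stereocentre disappears once its task is done.

Step 10
Reactants: 14 C9 ketone; 6 iodomethane
Product: 16 (8aS)-2,5,5,8a-tetramethyl-3,5,6,7,8,8a-hexahydronaphthalen-1(2H)-one (C8 methyl, both C8 epimers), via lithium enolate 15 (not isolated)
Conditions: LiN(i-Pr)2 (LDA, 1.1 equiv), THF, −78 °C; MeI, −78 → 0 °C
Reagents that add atoms: iodomethane 6, CI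
Why: Kinetic enolate alkylation: the C9 ketone can enolise only toward C8, so the methyl group should be placed regiospecifically, and the configuration at C8 does not matter because step 11 erases it.

Step 11
Reactants: 16 C8-methyl ketone
Product: 18 (8aS)-2,5,5,8a-tetramethyl-3,5,6,7,8,8a-hexahydronaphthalen-1-yl trifluoromethanesulfonate (5,8-diene, C9 enol triflate), via potassium enolate 17 (not isolated)
Conditions: KN(SiMe3)2 (1.2 equiv), THF, −78 → 0 °C; PhNTf2, 0 °C → rt
Reagents that add atoms: N-phenylbis(trifluoromethanesulfonimide), O=S(=O)(N(c1ccccc1)S(=O)(=O)C(F)(F)F)C(F)(F)F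
Why: Enolate O-triflation, well known for 2,2,6-trisubstituted cyclohexanones: removal of the only remaining alpha-hydrogen (C8–H) gives the tetrasubstituted enolate 17, whose trapping on oxygen fixes the C8–C9 double bond of the target and activates C9 for coupling.

Step 12
Reactants: 18 dienyl triflate
Product: 20 (4S,4aS,8aS)-4-hydroxy-2,5,5,8a-tetramethyl-3,4,4a,5,6,7,8,8a-octahydronaphthalen-1-yl trifluoromethanesulfonate (5α-H, 6α-OH, trans-fused), via C6 alkylborane 19 (not isolated)
Conditions: BH3·THF (3 equiv), THF, 0 °C → rt; NaBO3·4H2O, THF–H2O, rt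
Reagents that add atoms: sodium perborate tetrahydrate (oxygen atom), [Na+].[Na+].O[B-]1(O)OO[B-](O)(O)OO1
Why: Hydroboration–oxidation: BH3 adds syn to the only electron-rich alkene, boron to the less substituted C6 and hydrogen to C5, from the alpha face opposite the axial C10 and C4 methyl groups, which sets 5α-H (trans fusion) and the C6 oxygen, while the tetrasubstituted, electron-poor triflate alkene is inert and perborate oxidises C–B with retention without hydrolysing the triflate.

Step 13
Reactants: 20 6α-hydroxy triflate
Product: 21 (4aS,8aS)-2,5,5,8a-tetramethyl-4-oxo-3,4,4a,5,6,7,8,8a-octahydronaphthalen-1-yl trifluoromethanesulfonate (6-oxo, C9 triflate)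
Conditions: Dess–Martin periodinane, CH2Cl2, 0 °C → rt
Reagents that add atoms: none
Why: Dess–Martin oxidation gives the C6 ketone without base, so the beta,gamma-placed C8–C9 double bond stays where it is and the trans fusion at C5 is kept.

Step 14
Reactants: 21 6-oxo triflate; 22 2-(2-bromoethyl)-2-methyl-1,3-dioxolane
Product: 24 13,13-(ethylenedioxy)-14,15-dinorlabd-8-en-6-one (5α-H, 10β-CH3), via alkylzinc bromide 23 (not isolated)
Conditions: 22, Zn dust, LiCl, THF, 50 °C; then 21, Pd(OAc)2 (5 mol %), 2-dicyclohexylphosphino-2',6'-dimethoxybiphenyl (SPhos, 10 mol %), THF–NMP, 60 °C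
Reagents that add atoms: 2-(2-bromoethyl)-2-methyl-1,3-dioxolane 22, CC1(CCBr)OCCO1
Why: Negishi sp2–sp3 cross-coupling: zinc insertion into the primary bromide gives the ketal-bearing alkylzinc 23, which tolerates the ketone, and the bulky electron-rich biarylphosphine favours oxidative addition into the hindered triflate and reductive elimination over beta-hydride loss, forming C9–C11.

Step 15
Reactants: 24 8-en-6-one ketal
Product: 26 7α-hydroxy-13,13-(ethylenedioxy)-14,15-dinorlabd-8-en-6-one, via potassium dienolate 25 (not isolated)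
Conditions: KN(SiMe3)2 (1.1 equiv), THF, −78 °C; 2-(phenylsulfonyl)-3-phenyloxaziridine (1.4 equiv), −78 °C; AcOH quench at −78 °C
Reagents that add atoms: 2-(phenylsulfonyl)-3-phenyloxaziridine, O=S(=O)(c1ccccc1)N1OC1c1ccccc1
Why: Enolate hydroxylation with an N-sulfonyloxaziridine (Davis oxidation): the doubly activated C7–H (alpha to C6=O and allylic) is removed much faster than the hindered C5–H, the extended enolate 25 reacts at its alpha carbon C7 so that the C8–C9 alkene stays out of conjugation, and oxygen should arrive on the alpha face opposite the axial C10 and C4 methyl groups, setting 7α-OH.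

Step 16
Reactants: 26 7α-hydroxy ketone
Product: 27 13,13-(ethylenedioxy)-14,15-dinorlabd-8-ene-6β,7α-diol
Conditions: NaBH4, MeOH–CH2Cl2, −20 °C
Reagents that add atoms: none
Why: Borohydride reduction under steric approach control: the beta face of C6=O is closed by the syn-axial C10 and C4 methyl groups, so hydride enters from the alpha face and should give the axial 6β-alcohol, trans to the 7α-hydroxyl.

Step 17
Reactants: 27 6β,7α-diol
Product: 28 6β-hydroxy-7α-(3-methylbutanoyloxy)-13,13-(ethylenedioxy)-14,15-dinorlabd-8-ene
Conditions: isovaleryl chloride (1.1 equiv), pyridine, 4-(dimethylamino)pyridine (DMAP, cat.), CH2Cl2, 0 °C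
Reagents that add atoms: 3-methylbutanoyl chloride, CC(C)CC(=O)Cl
Why: Site-selective DMAP-catalysed esterification: the allylic 7α-hydroxyl is far more accessible than the 6β-hydroxyl wedged between two syn-axial methyl groups, and the trans-diaxial arrangement rules out later acyl migration.

Step 18
Reactants: 28 7-isovalerate
Product: 29 6β-acetoxy-7α-(3-methylbutanoyloxy)-13,13-(ethylenedioxy)-14,15-dinorlabd-8-ene
Conditions: Ac2O, DMAP, pyridine, 50 °C
Reagents that add atoms: acetic anhydride, CC(=O)OC(C)=O
Why: DMAP-catalysed acetylation under forcing but non-acidic conditions esterifies the remaining hindered axial 6β-hydroxyl with retention, since only the O–H bond reacts.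

Step 19
Reactants: 29 diester ketal
Product: 30 6β-acetoxy-7α-(3-methylbutanoyloxy)-14,15-dinorlabd-8-en-13-one
Conditions: TsOH·H2O (10 mol %), THF–H2O, rt
Reagents that add atoms: water, O
Why: Acid-catalysed ketal hydrolysis: the dioxolane of an unhindered dialkyl ketone cleaves under mild aqueous acid that leaves both secondary esters and the allylic C7–O bond intact.

Step 20
Reactants: 30 methyl ketone; 31 allyl 2-(diethoxyphosphoryl)acetate
Product: 33 allyl (13E)-6β-acetoxy-7α-(3-methylbutanoyloxy)labda-8,13-dien-15-oate, via sodium phosphonate anion 32 (not isolated)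
Conditions: 31 (2.2 equiv), NaH (2.0 equiv), THF, 0 °C; then 30, 0 °C → 40 °C; chromatography
Reagents that add atoms: allyl 2-(diethoxyphosphoryl)acetate 31, C=CCOC(=O)CP(=O)(OCC)OCC
Why: Horner–Wadsworth–Emmons olefination: the stabilised anion 32 adds reversibly to the unhindered methyl ketone and eliminates through the less crowded oxaphosphetane, placing the ester trans to the larger C12 chain (13E, any Z isomer being removed by chromatography), while the soft anion leaves the hindered esters alone.

Step 21
Reactants: 33 allyl ester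
Product: 34 (13E)-6β-acetoxy-7α-(3-methylbutanoyloxy)labda-8,13-dien-15-oic acid (5S,6S,7S,10S), CNP0328312.2
Conditions: Pd(PPh3)4 (5 mol %), morpholine (5 equiv), THF, rt; dilute citric acid wash
Reagents that add atoms: none
Why: Tsuji–Trost-type deallylation: zerovalent palladium ionises only the unhindered allyl ester and morpholine traps the allyl unit, whereas the C7 allylic isovalerate on a tetrasubstituted ring alkene cannot be approached from its shielded beta face, so both acyl groups survive a step that uses neither acid nor hydroxide.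

**Compound list**

1 | ethyl 4-methylpent-4-enoate | C=C(C)CCC(=O)OCC | starting material
2 | 4-methylpent-4-enal | C=C(C)CCC=O | intermediate
3 | cyclohexane-1,3-dione | O=C1CCCC(=O)C1 | starting material
4 | alkylidene dione, 2-(4-methylpent-4-en-1-ylidene)cyclohexane-1,3-dione (not isolated) | C=C(C)CCC=C1C(=O)CCCC1=O | intermediate
5 | 2-(4-methylpent-4-en-1-yl)cyclohexane-1,3-dione | C=C(C)CCCC1C(=O)CCCC1=O | intermediate
6 | iodomethane | CI | starting material
7 | 2-methyl-2-(4-methylpent-4-en-1-yl)cyclohexane-1,3-dione | C=C(C)CCCC1(C)C(=O)CCCC1=O | intermediate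
8 | (2R,3R)-3-hydroxy-2-methyl-2-(4-methylpent-4-en-1-yl)cyclohexan-1-one | C=C(C)CCC[C@@]1(C)C(=O)CCC[C@H]1O | intermediate
9 | (2R,3R)-3-(tert-butyldimethylsilyloxy)-2-methyl-2-(4-methylpent-4-en-1-yl)cyclohexan-1-one | C=C(C)CCC[C@@]1(C)C(=O)CCC[C@H]1O[Si](C)(C)C(C)(C)C | intermediate
10 | potassium enolate of 9 (not isolated) | C=C(C)CCC[C@@]1(C)C([O-])=CCC[C@H]1O[Si](C)(C)C(C)(C)C.[K+] | intermediate
11 | (5R,6R)-5-(tert-butyldimethylsilyloxy)-6-methyl-6-(4-methylpent-4-en-1-yl)cyclohex-1-en-1-yl trifluoromethanesulfonate | C=C(C)CCC[C@@]1(C)C(OS(=O)(=O)C(F)(F)F)=CCC[C@H]1O[Si](C)(C)C(C)(C)C | intermediate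
12 | tert-butyldimethyl{[(1R,8aS)-5,5,8a-trimethyl-1,2,3,5,6,7,8,8a-octahydronaphthalen-1-yl]oxy}silane | CC1(C)CCC[C@@]2(C)C1=CCC[C@H]2O[Si](C)(C)C(C)(C)C | intermediate
13 | (1R,8aS)-5,5,8a-trimethyl-1,2,3,5,6,7,8,8a-octahydronaphthalen-1-ol | CC1(C)CCC[C@@]2(C)C1=CCC[C@H]2O | intermediate
14 | (8aS)-5,5,8a-trimethyl-3,5,6,7,8,8a-hexahydronaphthalen-1(2H)-one | CC1(C)CCC[C@@]2(C)C1=CCCC2=O | intermediate
15 | lithium enolate of 14 (not isolated) | CC1(C)CCC[C@@]2(C)C1=CCC=C2[O-].[Li+] | intermediate
16 | (8aS)-2,5,5,8a-tetramethyl-3,5,6,7,8,8a-hexahydronaphthalen-1(2H)-one, both C8 epimers | CC1(C)CCC[C@@]2(C)C1=CCC(C)C2=O | intermediate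
17 | potassium enolate of 16 (not isolated) | CC1(C)CCC[C@@]2(C)C1=CCC(C)=C2[O-].[K+] | intermediate
18 | (8aS)-2,5,5,8a-tetramethyl-3,5,6,7,8,8a-hexahydronaphthalen-1-yl trifluoromethanesulfonate | CC1(C)CCC[C@@]2(C)C1=CCC(C)=C2OS(=O)(=O)C(F)(F)F | intermediate
19 | C6 alkylborane, 6α-boryl-5α-H adduct of 18 (not isolated) | B[C@H]1CC(C)=C(OS(=O)(=O)C(F)(F)F)[C@@]2(C)CCCC(C)(C)[C@H]12 | intermediate
20 | (4S,4aS,8aS)-4-hydroxy-2,5,5,8a-tetramethyl-3,4,4a,5,6,7,8,8a-octahydronaphthalen-1-yl trifluoromethanesulfonate | O[C@H]1CC(C)=C(OS(=O)(=O)C(F)(F)F)[C@@]2(C)CCCC(C)(C)[C@H]12 | intermediate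
21 | (4aS,8aS)-2,5,5,8a-tetramethyl-4-oxo-3,4,4a,5,6,7,8,8a-octahydronaphthalen-1-yl trifluoromethanesulfonate | O=C1CC(C)=C(OS(=O)(=O)C(F)(F)F)[C@@]2(C)CCCC(C)(C)[C@H]12 | intermediate
22 | 2-(2-bromoethyl)-2-methyl-1,3-dioxolane | CC1(CCBr)OCCO1 | starting material
23 | alkylzinc bromide, [2-(2-methyl-1,3-dioxolan-2-yl)ethyl]zinc bromide (not isolated) | CC1(CC[Zn]Br)OCCO1 | intermediate
24 | 13,13-(ethylenedioxy)-14,15-dinorlabd-8-en-6-one | O=C1CC(C)=C(CCC3(C)OCCO3)[C@@]2(C)CCCC(C)(C)[C@H]12 | intermediate
25 | potassium dienolate of 24 (not isolated) | [K+].[O-]C1=CC(C)=C(CCC3(C)OCCO3)[C@@]2(C)CCCC(C)(C)[C@H]12 | intermediate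
26 | 7α-hydroxy-13,13-(ethylenedioxy)-14,15-dinorlabd-8-en-6-one | O=C1[C@@H](O)C(C)=C(CCC3(C)OCCO3)[C@@]2(C)CCCC(C)(C)[C@H]12 | intermediate
27 | 13,13-(ethylenedioxy)-14,15-dinorlabd-8-ene-6β,7α-diol | O[C@@H]1[C@@H](O)C(C)=C(CCC3(C)OCCO3)[C@@]2(C)CCCC(C)(C)[C@H]12 | intermediate
28 | 6β-hydroxy-7α-(3-methylbutanoyloxy)-13,13-(ethylenedioxy)-14,15-dinorlabd-8-ene | O[C@@H]1[C@@H](OC(=O)CC(C)C)C(C)=C(CCC3(C)OCCO3)[C@@]2(C)CCCC(C)(C)[C@H]12 | intermediate
29 | 6β-acetoxy-7α-(3-methylbutanoyloxy)-13,13-(ethylenedioxy)-14,15-dinorlabd-8-ene | CC(=O)O[C@@H]1[C@@H](OC(=O)CC(C)C)C(C)=C(CCC3(C)OCCO3)[C@@]2(C)CCCC(C)(C)[C@H]12 | intermediate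
30 | 6β-acetoxy-7α-(3-methylbutanoyloxy)-14,15-dinorlabd-8-en-13-one | CC(=O)O[C@@H]1[C@@H](OC(=O)CC(C)C)C(C)=C(CCC(C)=O)[C@@]2(C)CCCC(C)(C)[C@H]12 | intermediate
31 | allyl 2-(diethoxyphosphoryl)acetate | C=CCOC(=O)CP(=O)(OCC)OCC | starting material
32 | sodium phosphonate anion of 31 (not isolated) | [Na+].C=CCOC(=O)[CH-]P(=O)(OCC)OCC | intermediate
33 | allyl (13E)-6β-acetoxy-7α-(3-methylbutanoyloxy)labda-8,13-dien-15-oate | CC(=O)O[C@@H]1[C@@H](OC(=O)CC(C)C)C(C)=C(CC/C(C)=C/C(=O)OCC=C)[C@@]2(C)CCCC(C)(C)[C@H]12 | intermediate
34 | (13E)-6β-acetoxy-7α-(3-methylbutanoyloxy)labda-8,13-dien-15-oic acid | CC(=O)O[C@@H]1[C@@H](OC(=O)CC(C)C)C(C)=C(CC/C(C)=C/C(=O)O)[C@@]2(C)CCCC(C)(C)[C@H]12 | target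

**Step count**

Total step count: 21. Longest linear sequence: 21 steps (1 → 34); 3, 6, 22 and 31 are bought.

**Steps most likely to fail**

**Risk 1, step 7.**
- **What may go wrong:** Hydride may be transferred to the alkenylpalladium before the alkene inserts, which only removes the triflate. Alternatively, the neopentyl palladium may insert onward into the C5–C6 alkene and expand the ring before formate reaches it.
- **Fallback:** It keeps the C4–C5 carbopalladation but takes the reducing agent out of the cyclisation flask. It sets out from ketone 9.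
- Hydrazine hydrate and Et3N in refluxing EtOH should give the C5 hydrazone F1.
- I2 with 1,1,3,3-tetramethylguanidine in THF at 0 °C (Barton vinyl iodide synthesis) should give the C5 alkenyl iodide F2.
- Heating F2 with Pd(P(t-Bu)3)2 in toluene at 100 °C is a palladium-catalysed carboiodination. The same 6-exo insertion takes place, but the neopentyl palladium closes the cycle by C–I reductive elimination to give the bicyclic neopentyl iodide F3 (both C4 epimers).
- Lithium–iodine exchange with t-BuLi in Et2O–pentane at −78 °C, followed by an immediate MeOH quench, turns CH2I into CH3 and comes back to the route at 12. A tin hydride reduction is avoided because the neopentyl radical next to the alkene would undergo vinyl migration.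

**Risk 2, step 14.**
- **What may go wrong:** Oxidative addition into the triflate, which is flanked by the quaternary C10 and the C8 methyl, may be slow. Beta-hydride loss from the alkylpalladium would then lead to simple reduction of the triflate.
- **Fallback:** It replaces the sp2–sp3 coupling with an sp2–sp2 bond formation followed by reduction. It sets out from hydroxy triflate 20.
- A Heck reaction with but-3-en-2-one (Pd(OAc)2, PPh3, Et3N, DMF, 70 °C) should give the (11E)-6α-hydroxy-14,15-dinorlabda-8,11-dien-13-one F4.
- Conjugate reduction with [(Ph3P)CuH]6 in wet toluene saturates only the enone C11–C12 bond, giving 6α-hydroxy-14,15-dinorlabd-8-en-13-one F5.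
- Ethylene glycol with pyridinium p-toluenesulfonate in refluxing benzene ketalises the unhindered ketone to the 6α-hydroxy ketal F6.
- Dess–Martin oxidation of F6 comes back to the route at 24.

**Risk 3, step 15.**
- **What may go wrong:** Facial selectivity of oxygen transfer to the nearly flat dienolate may be poor. Proton transfer may draw the C8–C9 alkene into conjugation, or the ketol may transpose on warming.
- **Fallback:** It brings in the C7 oxygen at the ketone level and sets C7 by inversion. It sets out from 24.
- NaBH4 in MeOH delivers hydride from the alpha face to give the 6β-alcohol F7.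
- Ac2O, DMAP and pyridine give the 6β-acetate F8.
- Allylic oxidation with CrO3 and 3,5-dimethylpyrazole in CH2Cl2 at −20 °C oxidises the ring methylene C7 to the 6β-acetoxy-8-en-7-one F9.
- Luche reduction (NaBH4, CeCl3·7H2O, MeOH, −78 °C) from the open alpha face gives the 6β-acetoxy-7β-alcohol F10.
- A Mitsunobu reaction with 3-methylbutanoic acid, PPh3 and diisopropyl azodicarboxylate inverts C7 by attack from the alpha face and comes back to the route at 29.

**Further compounds**

F1 | step 7 | C5 hydrazone of 9 | C=C(C)CCC[C@@]1(C)C(=NN)CCC[C@H]1O[Si](C)(C)C(C)(C)C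
F2 | step 7 | C5 alkenyl iodide, tert-butyl{[(1R,2R)-3-iodo-2-methyl-2-(4-methylpent-4-en-1-yl)cyclohex-3-en-1-yl]oxy}dimethylsilane | C=C(C)CCC[C@@]1(C)C(I)=CCC[C@H]1O[Si](C)(C)C(C)(C)C
F3 | step 7 | bicyclic neopentyl iodide, 12 with one C4 methyl as CH2I (both C4 epimers) | CC1(CI)CCC[C@@]2(C)C1=CCC[C@H]2O[Si](C)(C)C(C)(C)C
F4 | step 14 | (11E)-6α-hydroxy-14,15-dinorlabda-8,11-dien-13-one | O[C@H]1CC(C)=C(/C=C/C(C)=O)[C@@]2(C)CCCC(C)(C)[C@H]12
F5 | step 14 | 6α-hydroxy-14,15-dinorlabd-8-en-13-one | O[C@H]1CC(C)=C(CCC(C)=O)[C@@]2(C)CCCC(C)(C)[C@H]12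
F6 | step 14 | 13,13-(ethylenedioxy)-14,15-dinorlabd-8-en-6α-ol | O[C@H]1CC(C)=C(CCC3(C)OCCO3)[C@@]2(C)CCCC(C)(C)[C@H]12
F7 | step 15 | 13,13-(ethylenedioxy)-14,15-dinorlabd-8-en-6β-ol | O[C@@H]1CC(C)=C(CCC3(C)OCCO3)[C@@]2(C)CCCC(C)(C)[C@H]12
F8 | step 15 | 6β-acetoxy-13,13-(ethylenedioxy)-14,15-dinorlabd-8-ene | CC(=O)O[C@@H]1CC(C)=C(CCC3(C)OCCO3)[C@@]2(C)CCCC(C)(C)[C@H]12
F9 | step 15 | 6β-acetoxy-13,13-(ethylenedioxy)-14,15-dinorlabd-8-en-7-one | CC(=O)O[C@@H]1C(=O)C(C)=C(CCC3(C)OCCO3)[C@@]2(C)CCCC(C)(C)[C@H]12
F10 | step 15 | 6β-acetoxy-13,13-(ethylenedioxy)-14,15-dinorlabd-8-en-7β-ol | CC(=O)O[C@@H]1[C@H](O)C(C)=C(CCC3(C)OCCO3)[C@@]2(C)CCCC(C)(C)[C@H]12
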